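**Retrosynthetic overview**
- Target ⇒ 1-[3,5-bis(benzyloxy)phenyl]heptadecan-2-one; the two O-benzyl groups are removed last by hydrogenolysis.
- Key disconnection ArCH2–C(=O): a benzyl-carbanion equivalent (the N–H hydrazone of 3,5-bis(benzyloxy)benzaldehyde) plus an acyl-cation equivalent (hexadecanenitrile), joined by the proposed ruthenium-catalysed hydrazone–nitrile addition and ketimine hydrolysis.
- Hydrazone ⇒ 3,5-bis(benzyloxy)benzaldehyde + hydrazine.
- Rings: none is formed. The benzene ring is bought intact in the aldehyde and the C15 chain in the nitrile.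

Assumption: the target has no stereocentre and no stereogenic double bond, so it is achiral and "the single enantiomer given" is simply the compound itself.

**Step 1**
Reactants: 1 3,5-bis(benzyloxy)benzaldehyde
Product: 2 (E)-[3,5-bis(benzyloxy)benzylidene]hydrazine
Conditions: N2H4·H2O (6 equiv), EtOH–THF (3:1), 0 °C to rt, 2 h, slow addition of 1 to the hydrazine; extractive work-up (CH2Cl2), used at once
Reagents that add atoms: hydrazine monohydrate, NN.O
Why: Hydrazone condensation of an aromatic aldehyde; adding 1 slowly to a six-fold excess of hydrazine keeps free aldehyde away from the product and so suppresses the azine, and the C=N bond forms as the E isomer (no stereocentre is created).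

**Step 2**
Reactants: 2 (E)-[3,5-bis(benzyloxy)benzylidene]hydrazine; 3 hexadecanenitrile
Product: 6 1-[3,5-bis(benzyloxy)phenyl]heptadecan-2-one, via diazenyl ketimine 4 (not isolated), via ketimine 5 (not isolated)
Conditions: 2 (1.5 equiv), 3 (1.0 equiv), [RuCl2(p-cymene)]2 (2.5 mol%), Me2PCH2CH2PMe2 (5 mol%), K3PO4 (30 mol%), THF, 60 °C, 24 h, Ar; then 2 M aq HCl, THF, 40 °C, 2 h
Reagents that add atoms: water, O
Why: Proposed new method: a ruthenium-catalysed deoxygenative Grignard-type addition of an aldehyde N–H hydrazone to an unactivated nitrile; the hydrazone, deprotonated and N-bound to divalent ruthenium as Ru–NH–N=CHAr, acts as a benzyl carbanion equivalent and delivers its carbon through a six-membered transition state to the carbon of the nitrile bound and polarised on the same metal, which forms the C1–C2 bond and gives diazenyl ketimine 4; base-induced loss of N2 from the C–N=NH group (the last event of a Wolff–Kishner reduction, eased here because the carbanion left behind is a benzylic 1-azaallyl anion) gives ketimine 5, whose metallated imine/enamide form is not electrophilic, so the addition stops after one C–C bond just as a Grignard addition to a nitrile does, and aqueous acid hydrolyses 5 to ketone 6 (no stereocentre remains); the closest known reaction type is the [RuCl2(p-cymene)]2–diphosphine-catalysed addition of N–H hydrazones to aldehydes, ketones, imines and CO2, in which nitriles have not been shown as acceptors.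

**Step 3**
Reactants: 6 1-[3,5-bis(benzyloxy)phenyl]heptadecan-2-one
Product: 7 1-(3,5-dihydroxyphenyl)heptadecan-2-one
Conditions: H2 (1 atm), Pd/C (10 wt% Pd, 5 mol% Pd), EtOAc–EtOH (1:1), rt, 4 h
Reagents that add atoms: none
Why: Heterogeneous catalytic hydrogenolysis of aryl benzyl ethers; the two benzylic C–O bonds are cleaved at 1 atm and rt while the non-conjugated dialkyl ketone, the arene and the alkyl chain are untouched, so the free resorcinol target is released without acid or base.

**Compound list**
1 | 3,5-bis(benzyloxy)benzaldehyde | O=Cc1cc(OCc2ccccc2)cc(OCc2ccccc2)c1 | starting material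
2 | (E)-[3,5-bis(benzyloxy)benzylidene]hydrazine (N–H hydrazone of 1) | N/N=C/c1cc(OCc2ccccc2)cc(OCc2ccccc2)c1 | intermediate
3 | hexadecanenitrile | CCCCCCCCCCCCCCCC#N | starting material
4 | 1-[3,5-bis(benzyloxy)phenyl]-1-diazenylheptadecan-2-imine (racemic at C1, transient) | CCCCCCCCCCCCCCCC(=N)C(N=N)c1cc(OCc2ccccc2)cc(OCc2ccccc2)c1 | intermediate
5 | 1-[3,5-bis(benzyloxy)phenyl]heptadecan-2-imine | CCCCCCCCCCCCCCCC(=N)Cc1cc(OCc2ccccc2)cc(OCc2ccccc2)c1 | intermediate
6 | 1-[3,5-bis(benzyloxy)phenyl]heptadecan-2-one | CCCCCCCCCCCCCCCC(=O)Cc1cc(OCc2ccccc2)cc(OCc2ccccc2)c1 | intermediate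
7 | 1-(3,5-dihydroxyphenyl)heptadecan-2-one (achiral) | CCCCCCCCCCCCCCCC(=O)Cc1cc(O)cc(O)c1 | target

**Total step count:** 3
**Longest linear sequence:** 3 steps (1 → 2 → 6 → 7; nitrile 3 is bought and enters in step 2).

**Steps most likely to fail, highest risk first**

- Step 2 (the proposed new step). An aliphatic nitrile may be too weak an acceptor for the ruthenium-bound hydrazone. Plain Wolff–Kishner reduction of 2 to the methylarene, azine formation or N-attack of the hydrazone on the nitrile could then dominate. The fallback uses known chemistry: homologation of an aldehyde with an aryldiazomethane made in situ from a tosylhydrazone salt (Bamford–Stevens generation, then 1,2-hydride shift). It sets out from 1 and 3 and comes back to the route at 6. Aldehyde 1 is condensed with TsNHNH2 in MeOH at rt to N'-[(E)-3,5-bis(benzyloxy)benzylidene]-4-methylbenzenesulfonohydrazide F1. Nitrile 3 is reduced with iBu2AlH in toluene at −78 °C and hydrolysed with 1 M aq HCl to hexadecanal F2. F1 and F2 are then heated with NaOEt in EtOH at 80 °C; the salt of F1 fragments to [3,5-bis(benzyloxy)phenyl]diazomethane F3, which adds to the carbonyl carbon of F2 and, by 1,2-hydride shift with loss of nitrogen, gives ketone 6.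

- Step 1. The N–H hydrazone 2 can disproportionate to azine and hydrazine during concentration, which would starve step 2 of its nucleophile. The fallback is a two-stage transhydrazonation. It sets out from 1 and comes back at 2. Aldehyde 1 is condensed with N,N-dimethylhydrazine (EtOH, cat. AcOH, rt) to (E)-3,5-bis(benzyloxy)benzaldehyde N,N-dimethylhydrazone F4, a storable compound that cannot form an azine. F4 is then heated with excess anhydrous hydrazine in EtOH at reflux, which exchanges the dimethylamino-imine unit for the N–H hydrazone and gives 2 free of azine.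

- Step 3. Prolonged hydrogenation could partly reduce the ketone to the carbinol. The fallback masks the ketone before debenzylation. It sets out from 6 and comes back at 7. Ketone 6 is ketalised with ethane-1,2-diol (cat. TsOH, toluene, Dean–Stark) to 2-[3,5-bis(benzyloxy)benzyl]-2-pentadecyl-1,3-dioxolane F5. F5 is hydrogenolysed (H2, Pd(OH)2/C, EtOAc–MeOH, rt) to 5-[(2-pentadecyl-1,3-dioxolan-2-yl)methyl]benzene-1,3-diol F6. The dioxolane is then removed with 1 M aq HCl in THF at rt to give 7.

**Further compounds**
F1 | step 2 | N'-[(E)-3,5-bis(benzyloxy)benzylidene]-4-methylbenzenesulfonohydrazide | Cc1ccc(cc1)S(=O)(=O)N/N=C/c1cc(OCc2ccccc2)cc(OCc2ccccc2)c1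
F2 | step 2 | hexadecanal | CCCCCCCCCCCCCCCC=O
F3 | step 2 | [3,5-bis(benzyloxy)phenyl]diazomethane | [N-]=[N+]=Cc1cc(OCc2ccccc2)cc(OCc2ccccc2)c1
F4 | step 1 | (E)-3,5-bis(benzyloxy)benzaldehyde N,N-dimethylhydrazone | CN(C)/N=C/c1cc(OCc2ccccc2)cc(OCc2ccccc2)c1
F5 | step 3 | 2-[3,5-bis(benzyloxy)benzyl]-2-pentadecyl-1,3-dioxolane | CCCCCCCCCCCCCCCC1(Cc2cc(OCc3ccccc3)cc(OCc3ccccc3)c2)OCCO1
F6 | step 3 | 5-[(2-pentadecyl-1,3-dioxolan-2-yl)methyl]benzene-1,3-diol | CCCCCCCCCCCCCCCC1(Cc2cc(O)cc(O)c2)OCCO1
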